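Norbornane atoms are C1–C7, chroman atoms primed. The norbornane is disconnected at the bond between spiro carbon C2 (= C2', bearing the ring oxygen) and bridgehead C1, so that ring C1–C2–C3–C4–C7 is closed last onto a chroman that already carries C3(CH3)2 and an intact cyclopent-3-enyl ring (C4, C5, C6, C1, C7). The key step exploits C2 being an O-substituted tertiary centre: hydrogen-atom transfer to a 4H-chromene enol ether gives the C2 α-alkoxy radical, which adds 5-exo to the cyclopentene and is reduced, setting C1, C2 and C4 under control of C4'. C4' comes from a copper-catalysed asymmetric conjugate addition to a commercial coumarin; demethylation and double formylation finish.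

Key step: step 5

Assumption: 4-bromocyclopent-1-ene (1) is taken as a commercial catalogue compound.

Step 1
Reactants: 1 4-bromocyclopent-1-ene; 2 2-methylpropanoic acid
Product: 3 2-(cyclopent-3-en-1-yl)-2-methylpropanoic acid
Conditions: LiN(i-Pr)2 (2.2 equiv), THF, 0 → 45 °C; then 1, 0 °C → rt; aq. HCl
Reagents that add atoms: none
Why: The lithium dianion of the acid is a compact, strongly nucleophilic tertiary carbanion that should displace the secondary bromide by SN2 (carboxylic acid dianion alkylation) and so create the quaternary carbon; no stereocentre is formed.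

Step 2
Reactants: 3 2-(cyclopent-3-en-1-yl)-2-methylpropanoic acid
Product: 4 2-(cyclopent-3-en-1-yl)-2-methylpropanoyl chloride
Conditions: (COCl)2, DMF (cat.), CH2Cl2, 0 °C → rt
Reagents that add atoms: oxalyl chloride ClC(=O)C(=O)Cl
Why: Standard acid chloride formation through the chloroiminium catalyst; the isolated ring alkene should be inert.

Step 3
Reactants: 5 5,7-dimethoxy-2H-chromen-2-one (5,7-dimethoxycoumarin); 6 (2-methylpropyl)magnesium bromide; 4 2-(cyclopent-3-en-1-yl)-2-methylpropanoyl chloride
Product: 8 (3R,4S)-3-[2-(cyclopent-3-en-1-yl)-2-methylpropanoyl]-5,7-dimethoxy-4-(2-methylpropyl)chroman-2-one, via bromomagnesium enolate 7 (not isolated)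
Conditions: CuBr·SMe2 (5 mol %), 1-[2-(dicyclohexylphosphino)ferrocenyl]ethyldiphenylphosphine (reversed Josiphos ligand, enantiomer that delivers 4S, 6 mol %), 6, t-BuOMe, −72 °C; then 4, −72 → 0 °C; aq. NH4Cl
Reagents that add atoms: none
Why: Copper-catalysed asymmetric conjugate addition of the Grignard reagent to the coumarin should set C4 (the later C4') as S through face selection by the chiral copper–diphosphine complex, and the bromomagnesium enolate is then C-acylated by 4 (Claisen-type acylation favoured by magnesium chelation), the C3 centre so formed being lost in step 4.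

Step 4
Reactants: 8 (3R,4S)-3-[2-(cyclopent-3-en-1-yl)-2-methylpropanoyl]-5,7-dimethoxy-4-(2-methylpropyl)chroman-2-one
Product: 11 (4S)-2-[2-(cyclopent-3-en-1-yl)propan-2-yl]-5,7-dimethoxy-4-(2-methylpropyl)-4H-chromene, via keto acid 9 (not isolated), via keto phenol 10 (not isolated)
Conditions: LiOH, THF/H2O, 40 °C; 1 M HCl (pH 2), 50 °C; then PPTS (cat.), 4 Å MS, toluene, 70 °C
Reagents that add atoms: none
Why: Saponification of the aryl lactone and acidification give the β-keto acid, which decarboxylates, and the phenolic ketone then cyclodehydrates to the only possible enol ether because the other α-carbon is quaternary; C4 is not enolisable and should keep its configuration.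

Step 5
Reactants: 11 (4S)-2-[2-(cyclopent-3-en-1-yl)propan-2-yl]-5,7-dimethoxy-4-(2-methylpropyl)-4H-chromene
Product: 12 (1R,2R,4S,4'S)-5',7'-dimethoxy-3,3-dimethyl-4'-(2-methylpropyl)spiro[bicyclo[2.2.1]heptane-2,2'-chromane]
Conditions: Mn(dpm)3 [tris(2,2,6,6-tetramethylheptane-3,5-dionato)manganese] (10 mol %), PhSiH3 (slow addition), t-BuOOH, i-PrOH/hexane (0.005 M), 22 °C
Reagents that add atoms: none
Why: A manganese hydride made from Mn(dpm)3 and PhSiH3 transfers a hydrogen atom to C3' of the enol ether (Markovnikov MHAT), the tertiary α-alkoxy radical at C2' adds to one alkene carbon (the later C1) of the pendant cyclopentene, and the secondary C6 radical is then reduced by a second hydrogen-atom transfer. The closest known reaction types are the MHAT reductive cyclisation of dienes (Mukaiyama-type hydrofunctionalisation conditions) and the tin hydride cyclisation of the 2-(cyclopent-3-enyl)ethyl radical to norbornane. Ring C1–C2–C3–C4–C7 closes in the 5-exo-trig mode, accelerated by the gem-dimethyl group at C3. C2 is set by bond formation on the radical face anti to the C4' isobutyl group, which leaves the bulky C3 arm equatorial and cis to isobutyl. C1 and C4 are set by the choice between the two diastereotopic alkene carbons: the C3' methylene should take the exo position beside H1 and the smaller ring oxygen the endo position over the C1=C6 π bond, which gives the O-endo spirocycle. The step needs hydrogen-atom transfer to the enol ether and not to the ring alkene, and cyclisation before radical reduction; the more electron-rich, trisubstituted enol ether and high dilution with slow silane addition should secure both.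

Step 6
Reactants: 12 (1R,2R,4S,4'S)-5',7'-dimethoxy-3,3-dimethyl-4'-(2-methylpropyl)spiro[bicyclo[2.2.1]heptane-2,2'-chromane]
Product: 13 (1R,2R,4S,4'S)-3,3-dimethyl-4'-(2-methylpropyl)spiro[bicyclo[2.2.1]heptane-2,2'-chromane]-5',7'-diol
Conditions: NaSEt (excess), DMF, 150 °C; aq. HCl
Reagents that add atoms: none
Why: Thiolate SN2 attack at the two O-methyl carbons (nucleophilic aryl methyl ether cleavage) should free both phenols without acid, so the tertiary spiro ether and all stereocentres stay untouched.

Step 7
Reactants: 13 (1R,2R,4S,4'S)-3,3-dimethyl-4'-(2-methylpropyl)spiro[bicyclo[2.2.1]heptane-2,2'-chromane]-5',7'-diol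
Product: 14 (1R,2R,4S,4'S)-5',7'-dihydroxy-3,3-dimethyl-4'-(2-methylpropyl)spiro[bicyclo[2.2.1]heptane-2,2'-chromane]-6',8'-dicarbaldehyde
Conditions: POCl3, DMF, MeCN, 0 → 40 °C; then H2O, 60 °C
Reagents that add atoms: N,N-dimethylformamide CN(C)C=O; water O
Why: Vilsmeier–Haack formylation should occur at the only two free ring positions (C6' and C8'), both activated by three oxygen substituents, and hydrolysis of the bis-iminium salt gives the dialdehyde without ionising the hindered spiro ether.

Compound list
1 | 4-bromocyclopent-1-ene | BrC1CC=CC1 | starting material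
2 | 2-methylpropanoic acid | CC(C)C(=O)O | starting material
3 | 2-(cyclopent-3-en-1-yl)-2-methylpropanoic acid | CC(C)(C1CC=CC1)C(=O)O | intermediate
4 | 2-(cyclopent-3-en-1-yl)-2-methylpropanoyl chloride | CC(C)(C1CC=CC1)C(=O)Cl | intermediate
5 | 5,7-dimethoxy-2H-chromen-2-one (5,7-dimethoxycoumarin) | COc1cc(OC)c2C=CC(=O)Oc2c1 | starting material
6 | (2-methylpropyl)magnesium bromide | CC(C)C[Mg]Br | starting material
7 | bromomagnesium enolate of (4S)-5,7-dimethoxy-4-(2-methylpropyl)chroman-2-one | CC(C)C[C@H]1C=C(O[Mg]Br)Oc2cc(OC)cc(OC)c21 | intermediate (not isolated)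
8 | (3R,4S)-3-[2-(cyclopent-3-en-1-yl)-2-methylpropanoyl]-5,7-dimethoxy-4-(2-methylpropyl)chroman-2-one (3,4-trans, C3 epimerisable) | CC(C)C[C@H]1[C@H](C(=O)C(C)(C)C2CC=CC2)C(=O)Oc2cc(OC)cc(OC)c21 | intermediate
9 | (2R,3S)-2-[2-(cyclopent-3-en-1-yl)-2-methylpropanoyl]-3-(2-hydroxy-4,6-dimethoxyphenyl)-5-methylhexanoic acid | CC(C)C[C@@H]([C@@H](C(=O)O)C(=O)C(C)(C)C1CC=CC1)c1c(O)cc(OC)cc1OC | intermediate (not isolated)
10 | (5S)-2-(cyclopent-3-en-1-yl)-5-(2-hydroxy-4,6-dimethoxyphenyl)-2,7-dimethyloctan-3-one | CC(C)C[C@@H](CC(=O)C(C)(C)C1CC=CC1)c1c(O)cc(OC)cc1OC | intermediate (not isolated)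
11 | (4S)-2-[2-(cyclopent-3-en-1-yl)propan-2-yl]-5,7-dimethoxy-4-(2-methylpropyl)-4H-chromene | CC(C)C[C@H]1C=C(C(C)(C)C2CC=CC2)Oc2cc(OC)cc(OC)c21 | intermediate
12 | (1R,2R,4S,4'S)-5',7'-dimethoxy-3,3-dimethyl-4'-(2-methylpropyl)spiro[bicyclo[2.2.1]heptane-2,2'-chromane] | CC(C)C[C@H]1C[C@@]2(Oc3cc(OC)cc(OC)c31)[C@@H]1CC[C@@H](C1)C2(C)C | intermediate
13 | (1R,2R,4S,4'S)-3,3-dimethyl-4'-(2-methylpropyl)spiro[bicyclo[2.2.1]heptane-2,2'-chromane]-5',7'-diol | CC(C)C[C@H]1C[C@@]2(Oc3cc(O)cc(O)c31)[C@@H]1CC[C@@H](C1)C2(C)C | intermediate
14 | (1R,2R,4S,4'S)-5',7'-dihydroxy-3,3-dimethyl-4'-(2-methylpropyl)spiro[bicyclo[2.2.1]heptane-2,2'-chromane]-6',8'-dicarbaldehyde | CC(C)C[C@H]1C[C@@]2(Oc3c(C=O)c(O)c(C=O)c(O)c31)[C@@H]1CC[C@@H](C1)C2(C)C | target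

Total step count: 7. Longest linear sequence: 7 steps (from 1 and 2 through 3, 4, 8, 11, 12 and 13 to 14).

Steps most likely to fail

Step 5 (key step). Hydrogen-atom delivery to the C2' radical, or a 1,5-hydrogen shift from the allylic ring CH2, may outrun the strained 5-exo closure, and the exo/endo placement of the ring oxygen against C3' may be poorly discriminated. The fallback sets out from 11 and returns at 12, closing the ring by the polar π-route instead. HCl (1 equiv) and SnCl4 in CH2Cl2 at −78 °C should convert the enol ether of 11 into the C2' oxocarbenium ion. This ion is attacked by the cyclopentene (Prins-type cation–olefin cyclisation, the classical 2-(cyclopent-3-enyl)ethyl to 2-norbornyl cation closure) with exo capture of chloride at C6, giving the 6-exo-chloro spirocycle F1. Radical dechlorination of F1 (Bu3SnH, AIBN, benzene, 80 °C) should then give 12.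

Step 3. Conjugate addition to the electron-rich coumarin, hindered by the peri 5-methoxy group, may be so slow that uncatalysed 1,2-addition or racemic 1,4-addition erodes the enantiopurity, and acylation of the enolate by the hindered acid chloride may be sluggish. The fallback sets out from 4 and returns at 8, setting C4 by iminium catalysis instead. Commercial 3,5-dimethoxyphenol and (E)-5-methylhex-2-enal, with a diarylprolinol silyl ether (enantiomer chosen for 4S), should undergo asymmetric Friedel–Crafts alkylation and hemiacetalisation to the lactol (4S)-5,7-dimethoxy-4-(2-methylpropyl)chroman-2-ol F2. Oxidation (PhI(OAc)2, TEMPO cat.) gives the lactone (4S)-5,7-dimethoxy-4-(2-methylpropyl)chroman-2-one F3. The lithium enolate of F3 (LiN(SiMe3)2, THF, −78 °C) is C-acylated with 4 to give 8.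

Step 1. E2 elimination of the homoallylic secondary bromide to cyclopentadiene may outcompete substitution by the hindered dianion. The fallback sets out from 1 and returns at 3, building the quaternary carbon with the smaller nitrile-stabilised carbanion. Lithiated 2-methylpropanenitrile (LiN(i-Pr)2, THF, −78 °C → rt) alkylated with 1 should give 2-(cyclopent-3-en-1-yl)-2-methylpropanenitrile F4, which is hydrolysed (KOH, ethylene glycol, 160 °C; then HCl) to 3.

Further compounds
F1 | step 5 | 6-exo-chloro-5',7'-dimethoxy-3,3-dimethyl-4'-(2-methylpropyl)spiro[bicyclo[2.2.1]heptane-2,2'-chromane], other stereocentres as in 12 | CC(C)C[C@H]1C[C@@]2(Oc3cc(OC)cc(OC)c31)[C@@H]1[C@@H](Cl)C[C@@H](C1)C2(C)C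
F2 | step 3 | (4S)-5,7-dimethoxy-4-(2-methylpropyl)chroman-2-ol (anomeric mixture) | CC(C)C[C@H]1CC(O)Oc2cc(OC)cc(OC)c21
F3 | step 3 | (4S)-5,7-dimethoxy-4-(2-methylpropyl)chroman-2-one | CC(C)C[C@H]1CC(=O)Oc2cc(OC)cc(OC)c21
F4 | step 1 | 2-(cyclopent-3-en-1-yl)-2-methylpropanenitrile | CC(C)(C#N)C1CC=CC1
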